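Ring A carries the isobutyryl group at C-1, oxygen at C-2, C-4 and C-6, and the two methine arms at C-3 and C-5; each arm ends in a syncarpyl ring (rings B and C).
Cuts: first the four O-alkyl masks and the C-1–acyl bond, then ring A at C-2–C-3 and C-4–C-5 (C-1–C-2 opens and re-closes in the same cascade), and last the methine–alkyne bond and the methine=ring double bond of the single building block.
Enabling feature: oxygen-bearing and carbon-bearing atoms alternate around ring A, and C-3 and C-5 carry the same arm. C-3–C-4 and C-5–C-6 are therefore two copies of one arm-bearing alkoxyalkyne set head to tail, and C-1–C-2 is a ketene unit.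
Forward: rings B and C come ready-made in syncarpic acid. Condensation, conjugate alkynylation and O-methylation give one ynol ether, and half of it is turned into a cyclobutenone. Fusing the two halves forms ring A last, and C-1 acylation and ether cleavage end the route.
Stereochemistry: one catalytic asymmetric conjugate alkynylation sets the R methine. The same ynol ether delivers both arms, so the product is R,R; residual S material ends mainly in the separable R,S diastereomer, and no later step makes or breaks a bond at a methine.

Key step: step 5

Assumption: precedent does not fix the sense of induction of the PINAP ligand for this acceptor; the route is written for the ligand isomer that directs attack to the Si face of the alkylidene carbon of 4, and the sense is confirmed when the configuration of 7 is checked.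
Shorthand: "arm" = (1R)-1-(2-methoxy-3,3,5,5-tetramethyl-4,6-dioxocyclohex-1-en-1-yl)-2-methylpropyl, attached through its methine carbon. N-PINAP = 4-[2-(diphenylphosphanyl)naphthalen-1-yl]-N-(1-phenylethyl)phthalazin-1-amine.

Step 1
Reactants: 1 syncarpic acid (2,2,4,4-tetramethylcyclohexane-1,3,5-trione); 2 isobutyraldehyde
Product: 4 isobutylidenesyncarpic acid [2,2,4,4-tetramethyl-6-(2-methylpropylidene)cyclohexane-1,3,5-trione], via Mannich base 3 (not isolated)
Conditions: piperidine, CH2Cl2, rt; then 1 M aq. HCl, CH2Cl2, rt
Reagents that add atoms: none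
Why: Knoevenagel condensation run by way of the Mannich base: piperidine captures the first-formed alkylidene trione as adduct 3 and keeps it away from unreacted 1 (no 2:1 Michael adduct), and protonation of the amine then triggers retro-Michael elimination to 4, which has no stereocentre.

Step 2
Reactants: 4 isobutylidenesyncarpic acid; 5 ethoxyacetylene
Product: 7 ynol ether 4-[(3R)-1-ethoxy-4-methylpent-1-yn-3-yl]-5-methoxy-2,2,6,6-tetramethylcyclohex-4-ene-1,3-dione, via ammonium enolate 6 (not isolated)
Conditions: [Cu(MeCN)4]PF6 (10 mol %), (S,M)- or (R,P)-N-PINAP (11 mol %, with the enantiomer chosen for the R methine), iPr2NEt (1.2 equiv), 5 (3 equiv), toluene, −20 → 0 °C, slow addition of 4; then Me2SO4, MeCN, 0 °C → rt; aq. NaHCO3 work-up, Et3N-deactivated SiO2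
Reagents that add atoms: dimethyl sulfate, COS(=O)(=O)OC
Why: Proposed new method: iPr2NEt and the ligated monovalent copper convert 5 into a copper acetylide whose metal-bearing carbon is made more nucleophilic by the ethoxy group; it adds to the doubly activated alkylidene carbon of 4 inside the chiral pocket of the P,N ligand, attack on the Si face setting the R methine; the resulting vinylogous acid is held at once as its ammonium enolate 6, so it cannot protonate the ynol ether, and the hard electrophile Me2SO4 then alkylates the exposed oxygen rather than the fully shielded ring carbon; the closest known reaction type is the copper/PINAP-catalysed enantioselective conjugate addition of terminal alkynes to alkylidene Meldrum's acids (well suited to branched alkylidenes such as isobutylidene), which is run in water with aryl acetylenes and is moved here to an aprotic, amine-buffered medium because water and a free acid would hydrate an ynol ether.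

Step 3
Reactants: 7 ynol ether (half of the material); 8 trichloroacetyl chloride
Product: 10 4,4-dichloro-3-ethoxy-2-(arm)cyclobut-2-en-1-one, via dichloroketene 9 (not isolated)
Conditions: Zn–Cu couple, Et2O/DME, slow addition of 8, 0 °C → rt
Reagents that add atoms: none
Why: Ketene–alkyne [2+2] cycloaddition: zinc removes two chlorines from 8 to give the strongly electrophilic dichloroketene 9, whose carbonyl carbon is attacked by the nucleophilic arm-bearing alkyne carbon, so the arm ends at C-2 and the ethoxy group at C-3 of the four-membered ring; DME binds the ZnCl2, and the methine is untouched (its formal descriptor becomes S only because the CCl2 group raises the CIP rank of the new ring).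

Step 4
Reactants: 10 4,4-dichloro-3-ethoxy-2-(arm)cyclobut-2-en-1-one
Product: 11 3-ethoxy-2-(arm)cyclobut-2-en-1-one (methine R)
Conditions: Zn dust, AcOH, TMEDA, EtOH, 0 °C → rt
Reagents that add atoms: none
Why: Zinc reduction of an α,α-dichloroketone, the standard second half of the dichloroketene route to cyclobutenones; the AcOH/TMEDA buffer supplies protons without hydrolysing the two vinylogous esters, and the hindered ketones of ring B are inert to zinc.

Step 5
Reactants: 11 3-ethoxy-2-(arm)cyclobut-2-en-1-one; 7 ynol ether (the other half, 1.2 equiv)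
Product: 16 3,5-diethoxy-2,4-bis(arm)phenol (ring A: OH at C-2; OEt at C-4 and C-6; arms at C-3 and C-5; H at C-1; both methines R), via vinylketene 12 (not isolated), via vinylcyclobutenone 13 (not isolated), via dienylketene 14 (not isolated), via cyclohexadienone 15 (not isolated)
Conditions: toluene (degassed, 0.5 M), sealed tube, 80 → 100 °C; then 110 °C once 7 is consumed
Reagents that add atoms: none
Why: Heat opens 11 by a conrotatory four-electron electrocyclic reaction to the (1-ethoxyvinyl)ketene 12, whose ketene C=C adds to the triple bond of 7 in a [2+2] cycloaddition (new bonds C-2–C-3 and C-4–C-5) to give 13; a second four-electron opening breaks the old C-2–C-5 bond to give dienylketene 14, which closes C-1 onto C-2 and enolises through 15 to the phenol. The closest known reaction type is the Danheiser benzannulation of cyclobutenones with alkoxy- and siloxyalkynes, including 3-oxygenated cyclobutenones that lead to phloroglucinol ethers; only the size of the two arms is new. Ring A is the one ring closed, by disrotatory six-electron electrocyclisation of the isomer of 14 whose ketene and vinyl ends lie cis on the central double bond; the other isomer can only revert to 13, so the reversible opening feeds the productive one. No lasting stereocentre is formed: the quaternary carbon of 13 is erased by the next ring opening, and the two R methines are spectators at which no bond is made or broken in a neutral medium. The step needs head-to-tail regiochemistry, and the ethoxy group of 7 secures it by making the arm-bearing alkyne carbon (C-3) the nucleophilic end that attacks the ketene carbonyl carbon C-2, while the oxygen-bearing carbon C-4 joins C-5. The bath stays at or below 100 °C until 7 is used up, because ethyl ynol ethers lose ethylene by a retro-ene reaction at higher temperature, and only then is it raised to drive remaining 13 on to 16.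

Step 6
Reactants: 16 3,5-diethoxy-2,4-bis(arm)phenol; 17 isobutyryl chloride
Product: 18 1-[2,4-diethoxy-6-hydroxy-3,5-bis(arm)phenyl]-2-methylpropan-1-one (both methines R)
Conditions: TiCl4, CH2Cl2, −78 → −20 °C; cold aq. NaHCO3
Reagents that add atoms: none
Why: Friedel–Crafts acylation directed by the titanium phenoxide: C-1 is the only free ring position, lies ortho to the titanium-bearing C-2 oxygen and ortho/para to the two ethoxy groups, and should be acylated at low temperature faster than the Lewis acid can attack the vinylogous esters or ionise the benzylic bonds, the product being held as an unreactive titanium chelate.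

Step 7
Reactants: 18 1-[2,4-diethoxy-6-hydroxy-3,5-bis(arm)phenyl]-2-methylpropan-1-one
Product: 19 (R,R)-myrtucommulone A
Conditions: BBr3 (excess), CH2Cl2, −78 → 0 °C; ice-cold pH 7 phosphate buffer
Reagents that add atoms: none
Why: Lewis-acid ether cleavage: BBr3 binds each ether oxygen and bromide removes methyl or ethyl by SN2 attack at the alkyl carbon, so only O–alkyl bonds break, the methines stay R, and cold buffered hydrolysis of the borates releases the two enols and the two phenols.

Compound list
1 | syncarpic acid (2,2,4,4-tetramethylcyclohexane-1,3,5-trione) | CC1(C)C(=O)CC(=O)C(C)(C)C1=O | starting material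
2 | isobutyraldehyde | CC(C)C=O | starting material
3 | Mannich base, 5-hydroxy-2,2,6,6-tetramethyl-4-[2-methyl-1-(piperidin-1-yl)propyl]cyclohex-4-ene-1,3-dione (racemic) | CC(C)C(N1CCCCC1)C1=C(O)C(C)(C)C(=O)C(C)(C)C1=O | intermediate
4 | isobutylidenesyncarpic acid | CC(C)C=C1C(=O)C(C)(C)C(=O)C(C)(C)C1=O | intermediate
5 | ethoxyacetylene | C#COCC | starting material
6 | N,N-diisopropylethylammonium enolate of the (R)-conjugate adduct | CCOC#C[C@H](C1=C([O-])C(C)(C)C(=O)C(C)(C)C1=O)C(C)C.CC[NH+](C(C)C)C(C)C | intermediate
7 | ynol ether, 4-[(3R)-1-ethoxy-4-methylpent-1-yn-3-yl]-5-methoxy-2,2,6,6-tetramethylcyclohex-4-ene-1,3-dione | CCOC#C[C@H](C1=C(OC)C(C)(C)C(=O)C(C)(C)C1=O)C(C)C | intermediate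
8 | trichloroacetyl chloride | ClC(Cl)(Cl)C(Cl)=O | starting material
9 | dichloroketene | ClC(Cl)=C=O | intermediate
10 | 4,4-dichloro-3-ethoxy-2-(arm)cyclobut-2-en-1-one (methine as in 7, formal descriptor S) | CCOC1=C([C@H](C2=C(OC)C(C)(C)C(=O)C(C)(C)C2=O)C(C)C)C(=O)C1(Cl)Cl | intermediate
11 | 3-ethoxy-2-(arm)cyclobut-2-en-1-one (R) | CCOC1=C([C@H](C2=C(OC)C(C)(C)C(=O)C(C)(C)C2=O)C(C)C)C(=O)C1 | intermediate
12 | (1-ethoxyvinyl)ketene, 3-ethoxy-2-(arm)buta-1,3-dien-1-one | C=C(OCC)C(=C=O)[C@H](C1=C(OC)C(C)(C)C(=O)C(C)(C)C1=O)C(C)C | intermediate
13 | 3-ethoxy-4-(1-ethoxyvinyl)-2,4-bis(arm)cyclobut-2-en-1-one (methines as in 7, ring C-4 a transient mixture) | CCOC1=C([C@H](C2=C(OC)C(C)(C)C(=O)C(C)(C)C2=O)C(C)C)C(=O)C1(C(OCC)=C)[C@H](C3=C(OC)C(C)(C)C(=O)C(C)(C)C3=O)C(C)C | intermediate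
14 | dienylketene, 3,5-diethoxy-2,4-bis(arm)hexa-1,3,5-trien-1-one (ketene and vinyl ends cis) | O=C=C([C@H](C1=C(OC)C(C)(C)C(=O)C(C)(C)C1=O)C(C)C)/C(OCC)=C(\C(OCC)=C)[C@H](C2=C(OC)C(C)(C)C(=O)C(C)(C)C2=O)C(C)C | intermediate
15 | 3,5-diethoxy-2,4-bis(arm)cyclohexa-2,4-dien-1-one | O=C1CC(OCC)=C([C@H](C2=C(OC)C(C)(C)C(=O)C(C)(C)C2=O)C(C)C)C(OCC)=C1[C@H](C3=C(OC)C(C)(C)C(=O)C(C)(C)C3=O)C(C)C | intermediate
16 | 3,5-diethoxy-2,4-bis(arm)phenol (R,R) | Oc1cc(OCC)c([C@H](C2=C(OC)C(C)(C)C(=O)C(C)(C)C2=O)C(C)C)c(OCC)c1[C@H](C3=C(OC)C(C)(C)C(=O)C(C)(C)C3=O)C(C)C | intermediate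
17 | isobutyryl chloride | CC(C)C(=O)Cl | starting material
18 | 1-[2,4-diethoxy-6-hydroxy-3,5-bis(arm)phenyl]-2-methylpropan-1-one (R,R) | CC(C)C(=O)c1c(O)c([C@H](C2=C(OC)C(C)(C)C(=O)C(C)(C)C2=O)C(C)C)c(OCC)c([C@H](C3=C(OC)C(C)(C)C(=O)C(C)(C)C3=O)C(C)C)c1OCC | intermediate
19 | (R,R)-myrtucommulone A, 1-{2,4,6-trihydroxy-3,5-bis[(1R)-1-(2-hydroxy-3,3,5,5-tetramethyl-4,6-dioxocyclohex-1-en-1-yl)-2-methylpropyl]phenyl}-2-methylpropan-1-one | CC(C)C(=O)c1c(O)c([C@H](C2=C(O)C(C)(C)C(=O)C(C)(C)C2=O)C(C)C)c(O)c([C@H](C2=C(O)C(C)(C)C(=O)C(C)(C)C2=O)C(C)C)c1O | target

Total steps: 7. Longest linear sequence: 7 steps (1 → 4 → 7 → 10 → 11 → 16 → 18 → 19). The second benzannulation partner is compound 7 itself, so no separate branch has to be built.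

Steps most likely to fail

Step 2. Four processes could defeat it:
- sluggish turnover of the copper acetylide outside water
- poor facial selectivity
- removal of the isopropyl C–H of 4 by the amine (deconjugation)
- uncatalysed hetero-Diels–Alder addition of the neutral alkyne across the oxadiene of 4

The fallback sets out from 4 and 5 and returns at 7, using only known chemistry. EtMgBr in THF deprotonates 5 to ethoxyethynylmagnesium bromide F1, which adds 1,4 to 4 without a catalyst, as alkynyl Grignard reagents do with alkylidene malonate-type acceptors. Work-up with aqueous K2CO3 (never acid) keeps the product as the racemic potassium enolate F2. Phase-transfer methylation (Me2SO4, Bu4NHSO4, CH2Cl2/aq. K2CO3) gives the racemic ynol ether F3. Preparative chromatography on a chiral stationary phase with a neutral eluent separates 7 from its S enantiomer F4.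

Step 5. Four processes could defeat it:
- steric blockade of the [2+2] addition between two partners that each carry a branched arm, so that the vinylketene dimerises or recloses
- retro-ene loss of ethylene from the ynol ether if the donor-stabilised cyclobutenone opens only at higher temperature
- capture of the ketene by a carbonyl oxygen of its own arm
- attack of the new phenol on the neighbouring vinylogous ester with loss of methanol

The fallback sets out from 11 (with 5 and 4) and returns at 16. Heating 11 with the unhindered parent alkyne 5 (toluene, sealed tube, 80–100 °C) runs the same benzannulation with only one arm to place. It gives the mono-arm phenol F5, whose two free ring positions are equivalent. Its sodium phenoxide (NaH, THF) is then alkylated at carbon by Michael addition to 4, the established way of attaching syncarpyl arms to phloroglucinols. The new methine is not controlled, so the R,R adduct F6 is separated from the R,S epimer F7. TMSCHN2 (toluene/MeOH, 0 °C) then methylates only the much more acidic enol of F6 to give 16.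

Step 7. Three processes could defeat it:
- Lewis-acid-induced closure of a phenol oxygen onto the boron-activated enol carbon (cyclodehydration)
- ionisation of a benzylic C–C bond with loss of configuration
- incomplete cleavage of the C-4 ethyl ether that is flanked by both arms

The fallback sets out from 18 and returns at 19. It replaces electrophilic cleavage by two anionic SN2 dealkylations, in which diketones and phenols are present only as unreactive anions. LiCl in DMSO at 100–120 °C removes the two enol methyl groups, the usual unmasking of hindered vinylogous methyl esters, and mild acidification gives 4,6-di-O-ethylmyrtucommulone A F8. NaSEt in DMF at 100–120 °C then removes the ethyl groups from the two acyl-activated aryl ethers to give 19.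

Further compounds
F1 | step 2 | ethoxyethynylmagnesium bromide | CCOC#C[Mg]Br
F2 | step 2 | racemic potassium enolate of the conjugate adduct | CCOC#CC(C1=C([O-])C(C)(C)C(=O)C(C)(C)C1=O)C(C)C.[K+]
F3 | step 2 | racemic ynol ether (racemate of 7) | CCOC#CC(C1=C(OC)C(C)(C)C(=O)C(C)(C)C1=O)C(C)C
F4 | step 2 | S enantiomer of 7 | CCOC#C[C@@H](C1=C(OC)C(C)(C)C(=O)C(C)(C)C1=O)C(C)C
F5 | step 5 | mono-arm phenol, 3,5-diethoxy-4-(arm)phenol | Oc1cc(OCC)c([C@H](C2=C(OC)C(C)(C)C(=O)C(C)(C)C2=O)C(C)C)c(OCC)c1
F6 | step 5 | R,R adduct, as 16 but with a free enol in the C-3 arm | Oc1cc(OCC)c([C@H](C2=C(OC)C(C)(C)C(=O)C(C)(C)C2=O)C(C)C)c(OCC)c1[C@H](C3=C(O)C(C)(C)C(=O)C(C)(C)C3=O)C(C)C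
F7 | step 5 | R,S epimer of F6 at the new methine | Oc1cc(OCC)c([C@H](C2=C(OC)C(C)(C)C(=O)C(C)(C)C2=O)C(C)C)c(OCC)c1[C@@H](C3=C(O)C(C)(C)C(=O)C(C)(C)C3=O)C(C)C
F8 | step 7 | 4,6-di-O-ethylmyrtucommulone A (R,R) | CC(C)C(=O)c1c(O)c([C@H](C2=C(O)C(C)(C)C(=O)C(C)(C)C2=O)C(C)C)c(OCC)c([C@H](C3=C(O)C(C)(C)C(=O)C(C)(C)C3=O)C(C)C)c1OCC
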